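## The problem

Target 16 is an achiral diaryl ether in which ring A (C1 CO2Me, C2 ether oxygen, C3 H, C4 methyl, C5 prenyl, C6 OH) is joined through oxygen to C1' of ring B (C2' CH2OH, C4' and C6' OMe). The ether oxygen is flanked by the C1 ester on one ring and by the C2' and C6' substituents on the other, and both rings are electron-rich, so joining two finished arenes by substitution or copper-mediated coupling is unattractive. There is no stereocentre in 16; sp3 centres that appear on the way only have to be erasable, and none has to control another. The prenyl group must stand at C5 and not at C3, and it will not survive acid (chroman formation with the C6 hydroxyl), iodine or unselective hydrogenation, so it has to come late. The benzylic alcohol of ring B is prone to solvolysis and oxidation, and the C1 ester, although hindered and hydrogen-bonded, can acylate any carbanion tethered to the C2 oxygen. The feature that opens the synthesis is the oxygen pattern of ring B: oxygens on C4' and C6' in a 1,3 relation, the ether oxygen on C1' next to C6', and the hydroxymethyl on C2'. This is the pattern of a 4-aryloxy-5-(hydroxymethyl)cyclohexane-1,3-dione, one dehydrogenation below the arene; it divides into a malonate carbon (C1' with C6') and a four-carbon enone (C2' to C5'), and ring A without prenyl group is the symmetric diphenol 1, so the C1'–O bond can be made as an sp3 carbon–oxygen bond by alkylation.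

## Retrosynthesis

**Prenyl group (16 to 15, 14, 12 + 13).** The C5–CH2 bond is cut last. Direct C-prenylation of the phenol would give C5/C3/O mixtures, whereas a [3,3] shift from the C6 oxygen can only end at C5 because the other ortho carbon (C1) carries the ester. The precursor is the 1,1-dimethylallyl ether 15, which comes from the propargyl ether 14 by semihydrogenation, and 14 from phenol 12 and the tertiary propargylic chloride 13. The forward reactions must discriminate the phenol from the benzylic alcohol and must be neutral.

**Ring B arene (12 to 11).** The two O–CH3 bonds and one degree of unsaturation of ring B are removed, leading back to the 4-aryloxycyclohexane-1,3-dione 11 with its hydroxymethyl group silylated. Iodine in methanol does dehydrogenation and double O-methylation in one operation. Because the HI formed in methanol cleaves primary silyl ethers, the silyl group is planned to leave in the same step rather than in a separate deprotection. This removes all arene chemistry from ring B and replaces it by carbonyl chemistry.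

**Blocking ester (11 to 9, through acid 10).** A methoxycarbonyl group is put back on C1'. It is the second ester of the malonate that brings C1' in, it prevents enolisation at C1' during ring formation, and it is a β-keto ester that leaves by hydrolysis and decarboxylation. Hydroxide is preferred to chloride dealkylation (Krapcho) because the ring A ester is a salicylate, whose methyl group is as exposed to chloride as that of the β-keto ester, while its acyl carbon is shielded from hydroxide.

**Ring B carbocycle (9 to 3 + 7, through 8).** The C1'–C2' and C5'–C6' bonds are cut. This is the only pair of cuts that gives a stabilised carbanion carrying the aryloxy group (malonate 3) and a simple enone (7). The neighbouring cuts (C2'–C3' / C4'–C5', or C3'–C4' / C6'–C1') would need an α-aryloxy ketone enolate, which would attack the ring A ester. The precursors are an open-chain malonate and a five-carbon enone; the forward reaction must add 1,4, close from the methyl side and leave the ring A ester alone.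

**Ether oxygen (3 to 1 + 2).** The O–C1' bond is cut to the symmetric diphenol 1 and dimethyl chloromalonate 2. No aryl–oxygen bond has to be formed, and the symmetry of 1 removes any regiochemical question; the forward reaction has to stop at mono-alkylation.

**Enone (7 to 6 to 4 + 5).** The C2'=C3' double bond is cut by a Wittig transform to glycolaldehyde (as its dimer 4) and the acetonyl ylide 5, with silylation of the hydroxy enone 6 in between. A stabilised ylide secures the E geometry, which is needed only for clean conjugate addition.

## Roads not taken

**Alternative 1:** The cut removes the C2–O bond and the C1–carboxyl bond of ring A together. In the forward direction the silyl triflate A2 undergoes CsF-induced 1,2-elimination, the caesium phenoxide of the ring B phenol A3 adds at C2 (meta to the directing alkoxy group), and the C1 anion is carboxylated by CO2 to give acid A1. Esterification and removal of the two methoxymethyl groups would finish the synthesis.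
- Merits: the two most awkward bonds of ring A are made in one step, ring B stays aromatic throughout, and no redox adjustment is needed. After the key step this road is shorter than the chosen one.
- Weak points: A2 is itself a pentasubstituted arene whose five groups must be placed in fixed positions, which costs more steps than the whole of ring B in the chosen plan. The phenoxide of A3 is di-ortho-substituted and is reversibly carbonated by CO2. Protonation of the C1 anion competes with carboxylation; this three-component coupling is established for amines rather than phenoxides. The prenyl alkene can react with the strained intermediate in an ene fashion, and the final acidic removal of methoxymethyl groups endangers the ortho-prenyl phenol.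
- Comparison: against the better convergence of this road, the chosen plan sets bond formations that each have direct precedent (alkylation, Michael–Claisen, Claisen) and starting materials that are bought, not built.

**Alternative 2:** The cut takes ring A apart at C1–C6, C2–C3 and C5–C6. Forward, photochemical Wolff rearrangement of diazo ketone A5 in the presence of the ring B ethynyl ether A6, followed by [2+2] addition, four-electron ring opening and six-electron closure (Danheiser benzannulation), gives phenol A4, which is ring A without the ester.
- Merits: methyl and prenyl are placed by the structure of A5, so no Claisen sequence is needed, and ring B is carried as an arene.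
- Weak points: aryl ethynyl ethers with two ortho substituents such as A6 are hard to make and to keep. The prenyl alkene of A5 can intercept the rearranged intermediate intramolecularly. The C1 ester is missing and would have to be introduced afterwards by protection, ortho-metalation between the two oxygens and acylation, in the presence of allylic and benzylic C–H bonds.
- Comparison: the step count ends near that of the chosen plan. This road is better at fixing the C5 prenyl position; the chosen plan answers with an ester that is present from the first compound and with thermal, non-photochemical steps.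

**Alternative 3:** The cut takes ring A apart at C1–C2 and C3–C4. Forward, A6 adds across C3 and C6 of pyrone A8 (terminal alkyne carbon to C6, oxygen-bearing carbon to C3) and the bridged adduct loses CO2 to give A7, the complete carbon skeleton with ester, prenyl and both rings in place.
- Merits: this is the most convergent of all roads. A7 is two deprotections from 16, and the polarity of the ester-bearing pyrone and the ynol ether matches the required regiochemistry.
- Weak points: A8 is fully substituted, its C4 alkoxy group is a donor and C5/C6 carry alkyl groups, so the inverse-demand cycloaddition is deactivated and hindered and would need temperatures at which A6 does not persist. C5 prenylation of a 4-hydroxypyrone is not a solved problem, and A6 has the same availability problem as in alternative 2.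
- Comparison: if the cycloaddition worked, this road would be clearly shorter than the chosen one. The chosen plan sets against it that neither partner of its key step is fragile and that the key step runs in methanol with methoxide.

Key step: step 4

Remark: diones 9, 10 and 11 are written as diketones although they will exist largely as enols, and the chloride 13 is taken as the commercial form of 2-methylbut-3-yn-2-ol.

## Route

Step 1
Reactants: 1 methyl 2,6-dihydroxy-4-methylbenzoate; 2 dimethyl chloromalonate (dimethyl 2-chloropropanedioate)
Product: 3 dimethyl 2-[3-hydroxy-2-(methoxycarbonyl)-5-methylphenoxy]propanedioate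
Conditions: K2CO3, acetone, rt to 50 °C (1 in slight excess)
Reagents that add atoms: none
Why: Williamson-type O-alkylation of a phenoxide with an α-halomalonate, the usual route to aryloxymalonates; the two OH groups of 1 are equivalent, and after the first alkylation the remaining OH is hydrogen-bonded to the ester carbonyl and 3 is held as its malonate anion, so a second alkylation is slow. The chloride is preferred to the bromide because it transfers halogen to the electron-rich ring far less readily.

Step 2
Reactants: 4 glycolaldehyde dimer (1,4-dioxane-2,5-diol, 0.5 equiv); 5 1-(triphenylphosphoranylidene)propan-2-one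
Product: 6 (E)-5-hydroxypent-3-en-2-one
Conditions: THF, reflux
Reagents that add atoms: none
Why: Wittig olefination; the hemiacetal dimer opens to monomeric glycolaldehyde on heating and the stabilised acyl ylide gives the E-alkene, which cannot cyclise onto its own ketone.

Step 3
Reactants: 6 (E)-5-hydroxypent-3-en-2-one
Product: 7 (E)-5-[tri(propan-2-yl)silyloxy]pent-3-en-2-one
Conditions: TIPSCl, imidazole, CH2Cl2, 0 °C to rt
Reagents that add atoms: chlorotri(propan-2-yl)silane (TIPSCl), CC(C)[Si](Cl)(C(C)C)C(C)C
Why: Standard silylation of a primary alcohol; the triisopropylsilyl ether is chosen because it withstands methoxide and hydroxide in steps 4 and 5 and is released by the acid formed in step 6.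

Step 4
Reactants: 3 dimethyl 2-[3-hydroxy-2-(methoxycarbonyl)-5-methylphenoxy]propanedioate; 7 (E)-5-[tri(propan-2-yl)silyloxy]pent-3-en-2-one
Product: 9 methyl 1-[3-hydroxy-2-(methoxycarbonyl)-5-methylphenoxy]-2,4-dioxo-6-{[tri(propan-2-yl)silyloxy]methyl}cyclohexane-1-carboxylate (racemic diastereomer mixture), via open-chain Michael adduct 8 (not isolated)
Conditions: NaOMe (2.5 equiv), MeOH, 0 °C to reflux (7 added slowly); then 1 M HCl to pH 3
Reagents that add atoms: none
Why: NaOMe deprotonates the ring A phenol and the malonate C–H of 3, and the soft malonate anion adds to the β-carbon of 7 (C1'–C2' bond) to give 8 as its ketone enolate. Proton exchange through methanol gives the methyl-side enolate, whose carbon (C5') attacks one malonate ester (C6') in a 6-exo-trig Claisen closure; loss of methoxide and deprotonation of the resulting 1,3-dione (pKa about 5) pull the reversible conjugate addition forward. The closest known reaction type is the Michael–Claisen annulation of malonates with enones (the dimedone synthesis), which is also used with β-substituted enones to make resorcinol precursors. C2' is set in the conjugate addition and C1' when one of the two diastereotopic esters is attacked, both without control, which is acceptable because both centres become sp2 in step 6. The step needs 1,4- over 1,2-addition, which the stabilised anion secures, and closure from the methyl and not the methylene side, which would give a four-membered ring. It also needs the ring A ester to stay untouched: the ketone enolate would have to form a nine-membered ring to reach it, and 5-exo attack by the malonate carbanion is held back because that ester is flanked by two ortho substituents and conjugated to the ortho phenoxide, which is why the phenol is left free. All esters are methyl and the base is methoxide in methanol, so ester exchange changes nothing.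

Step 5
Reactants: 9 methyl 1-[3-hydroxy-2-(methoxycarbonyl)-5-methylphenoxy]-2,4-dioxo-6-{[tri(propan-2-yl)silyloxy]methyl}cyclohexane-1-carboxylate
Product: 11 methyl 2-({2,4-dioxo-6-[(triisopropylsilyloxy)methyl]cyclohexyl}oxy)-6-hydroxy-4-methylbenzoate (racemic diastereomer mixture), via carboxylic acid 10 (not isolated)
Conditions: KOH, MeOH/H2O, 60 °C; then 1 M HCl to pH 3, 40 °C
Reagents that add atoms: none
Why: Ester hydrolysis followed by decarboxylation of a β-keto acid, the second half of the dimedone protocol; hydroxide attacks the C1' ester (activated by the α-aryloxy group), whereas the ring A ester is di-ortho-substituted and conjugated to the phenoxide and is left. The dione is present as its enolate during hydrolysis, which protects the ring against retro-Claisen opening, and acid 10 loses CO2 through the C6' ketone on acidification; the new C1' centre is formed without control and is erased in step 6.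

Step 6
Reactants: 11 methyl 2-({2,4-dioxo-6-[(triisopropylsilyloxy)methyl]cyclohexyl}oxy)-6-hydroxy-4-methylbenzoate
Product: 12 methyl 2-hydroxy-6-[2-(hydroxymethyl)-4,6-dimethoxyphenoxy]-4-methylbenzoate
Conditions: I2 (2.2 equiv), MeOH, reflux
Reagents that add atoms: methanol, CO
Why: Oxidative aromatisation of a cyclohexane-1,3-dione with iodine in methanol, which gives resorcinol dimethyl ethers through acid-catalysed methyl enol ether formation, α-iodination and loss of HI. The HI liberated in methanol cleaves the primary silyl ether, so the alcohol is released in the same operation; ring A is deactivated by its ester and is not iodinated in the absence of base.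

Step 7
Reactants: 12 methyl 2-hydroxy-6-[2-(hydroxymethyl)-4,6-dimethoxyphenoxy]-4-methylbenzoate; 13 3-chloro-3-methylbut-1-yne
Product: 14 methyl 2-[2-(hydroxymethyl)-4,6-dimethoxyphenoxy]-4-methyl-6-[(2-methylbut-3-yn-2-yl)oxy]benzoate
Conditions: DBU, CuCl2·2H2O (cat.), MeCN, 0 °C to rt
Reagents that add atoms: none
Why: Copper-catalysed propargylic etherification of a phenol with a tertiary propargylic chloride, which runs through a copper acetylide and needs no SN2 attack at the tertiary carbon. DBU deprotonates only the phenol, so the neutral benzylic alcohol does not compete.

Step 8
Reactants: 14 methyl 2-[2-(hydroxymethyl)-4,6-dimethoxyphenoxy]-4-methyl-6-[(2-methylbut-3-yn-2-yl)oxy]benzoate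
Product: 15 methyl 2-[2-(hydroxymethyl)-4,6-dimethoxyphenoxy]-4-methyl-6-[(2-methylbut-3-en-2-yl)oxy]benzoate
Conditions: H2 (1 atm), Lindlar catalyst (Pd/CaCO3 poisoned with Pb(OAc)2), quinoline, EtOAc, rt
Reagents that add atoms: none
Why: Lindlar semihydrogenation of a terminal alkyne to the alkene; the poisoned catalyst leaves the aryl ethers, the benzylic alcohol and the ester untouched, and the reaction is stopped after one equivalent of hydrogen.

Step 9
Reactants: 15 methyl 2-[2-(hydroxymethyl)-4,6-dimethoxyphenoxy]-4-methyl-6-[(2-methylbut-3-en-2-yl)oxy]benzoate
Product: 16 methyl 6-hydroxy-2-[2-(hydroxymethyl)-4,6-dimethoxyphenoxy]-4-methyl-5-(3-methylbut-2-enyl)benzoate (CNP0583011.0)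
Conditions: xylenes, 130 °C
Reagents that add atoms: none
Why: Aromatic Claisen rearrangement ([3,3]) of a 1,1-dimethylallyl aryl ether, which delivers the allyl unit with inversion as a prenyl group to the ortho carbon. C1 is blocked by the ester, so only C5 can accept the group and rearomatise by tautomerisation, and the neutral thermal conditions suit the prenyl alkene and the benzylic alcohol.

## Compound list

1 | methyl 2,6-dihydroxy-4-methylbenzoate | COC(=O)c1c(O)cc(C)cc1O | starting material
2 | dimethyl chloromalonate (dimethyl 2-chloropropanedioate) | COC(=O)C(Cl)C(=O)OC | starting material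
3 | dimethyl 2-[3-hydroxy-2-(methoxycarbonyl)-5-methylphenoxy]propanedioate | COC(=O)C(Oc1cc(C)cc(O)c1C(=O)OC)C(=O)OC | intermediate
4 | glycolaldehyde dimer (1,4-dioxane-2,5-diol) | OC1COC(O)CO1 | starting material
5 | 1-(triphenylphosphoranylidene)propan-2-one | CC(=O)C=P(c1ccccc1)(c1ccccc1)c1ccccc1 | starting material
6 | (E)-5-hydroxypent-3-en-2-one | CC(=O)/C=C/CO | intermediate
7 | (E)-5-[tri(propan-2-yl)silyloxy]pent-3-en-2-one | CC(=O)/C=C/CO[Si](C(C)C)(C(C)C)C(C)C | intermediate
8 | dimethyl 2-[3-hydroxy-2-(methoxycarbonyl)-5-methylphenoxy]-2-{4-oxo-1-[tri(propan-2-yl)silyloxy]pentan-2-yl}propanedioate (racemic) | COC(=O)C(Oc1cc(C)cc(O)c1C(=O)OC)(C(=O)OC)C(CC(C)=O)CO[Si](C(C)C)(C(C)C)C(C)C | intermediate (not isolated)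
9 | methyl 1-[3-hydroxy-2-(methoxycarbonyl)-5-methylphenoxy]-2,4-dioxo-6-{[tri(propan-2-yl)silyloxy]methyl}cyclohexane-1-carboxylate (racemic diastereomer mixture) | COC(=O)C1(Oc2cc(C)cc(O)c2C(=O)OC)C(=O)CC(=O)CC1CO[Si](C(C)C)(C(C)C)C(C)C | intermediate
10 | 1-[3-hydroxy-2-(methoxycarbonyl)-5-methylphenoxy]-2,4-dioxo-6-{[tri(propan-2-yl)silyloxy]methyl}cyclohexane-1-carboxylic acid (racemic diastereomer mixture) | OC(=O)C1(Oc2cc(C)cc(O)c2C(=O)OC)C(=O)CC(=O)CC1CO[Si](C(C)C)(C(C)C)C(C)C | intermediate (not isolated)
11 | methyl 2-({2,4-dioxo-6-[(triisopropylsilyloxy)methyl]cyclohexyl}oxy)-6-hydroxy-4-methylbenzoate (racemic diastereomer mixture) | COC(=O)c1c(O)cc(C)cc1OC1C(=O)CC(=O)CC1CO[Si](C(C)C)(C(C)C)C(C)C | intermediate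
12 | methyl 2-hydroxy-6-[2-(hydroxymethyl)-4,6-dimethoxyphenoxy]-4-methylbenzoate | COC(=O)c1c(O)cc(C)cc1Oc1c(CO)cc(OC)cc1OC | intermediate
13 | 3-chloro-3-methylbut-1-yne | CC(C)(Cl)C#C | starting material
14 | methyl 2-[2-(hydroxymethyl)-4,6-dimethoxyphenoxy]-4-methyl-6-[(2-methylbut-3-yn-2-yl)oxy]benzoate | COC(=O)c1c(Oc2c(CO)cc(OC)cc2OC)cc(C)cc1OC(C)(C)C#C | intermediate
15 | methyl 2-[2-(hydroxymethyl)-4,6-dimethoxyphenoxy]-4-methyl-6-[(2-methylbut-3-en-2-yl)oxy]benzoate | COC(=O)c1c(Oc2c(CO)cc(OC)cc2OC)cc(C)cc1OC(C)(C)C=C | intermediate
16 | methyl 6-hydroxy-2-[2-(hydroxymethyl)-4,6-dimethoxyphenoxy]-4-methyl-5-(3-methylbut-2-enyl)benzoate (CNP0583011.0) | COC(=O)c1c(Oc2c(CO)cc(OC)cc2OC)cc(C)c(CC=C(C)C)c1O | target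

## Step count and risks

Total: 9 steps. Longest linear sequence: 8 steps (4 and 5 to 16, steps 2 to 9); the ring A branch joins after one step.

**Step 4 (key step).**
- What may go wrong: the conjugate addition creates a quaternary carbon next to a branched one and is reversible, so retro-addition may dominate before the Claisen closure traps the adduct. Meanwhile the enone can self-condense or be deprotonated at its γ-position, and the waiting malonate anion can slowly acylate itself on the ring A ester.
- Fallback: it sets out from 3 and comes back at 12. The enone is replaced by the ynone 5-{[tert-butyl(dimethyl)silyl]oxy}pent-3-yn-2-one F1, made in one step from commercial tert-butyldimethyl(prop-2-yn-1-yloxy)silane (n-BuLi, then N-methoxy-N-methylacetamide). Its sp carbon is unhindered and far more electrophilic, and the addition does not revert. NaOMe in methanol forms the same two bonds and gives methyl 6-({[tert-butyl(dimethyl)silyl]oxy}methyl)-1-[3-hydroxy-2-(methoxycarbonyl)-5-methylphenoxy]-2,4-dioxocyclohex-5-ene-1-carboxylate F2, which is already at the oxidation level of the arene. Methoxide is expected to remove its blocking ester as dimethyl carbonate in the same pot, because the departing carbanion is a resorcinolate, giving methyl 2-[2-({[tert-butyl(dimethyl)silyl]oxy}methyl)-4,6-dihydroxyphenoxy]-6-hydroxy-4-methylbenzoate F3. MeI (2.2 equiv) and K2CO3 in acetone methylate the two ring B phenols ahead of the hydrogen-bonded ring A phenol to give methyl 2-[2-({[tert-butyl(dimethyl)silyl]oxy}methyl)-4,6-dimethoxyphenoxy]-6-hydroxy-4-methylbenzoate F4, and Bu4NF in THF gives 12. Steps 5 and 6 are then not needed.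

**Step 6.**
- What may go wrong: once the silyl ether has been cleaved, the benzylic alcohol may be solvolysed by methanol under the HI that accumulates. Enol ether formation may stop at one carbonyl and leave a free ring B phenol, and HI may reductively remove the α-aryloxy group before aromatisation.
- Fallback: it sets out from 11 and comes back at 12. Dehydrogenation is separated from O-methylation and taken out of methanol. Hg(OAc)2 and NaOAc in AcOH (the classical aromatisation of cyclohexane-1,3-diones to resorcinols) should give methyl 2-{2,4-dihydroxy-6-[(triisopropylsilyloxy)methyl]phenoxy}-6-hydroxy-4-methylbenzoate F5 with the silyl ether in place. MeI and K2CO3 in acetone then give methyl 2-{2,4-dimethoxy-6-[(triisopropylsilyloxy)methyl]phenoxy}-6-hydroxy-4-methylbenzoate F6, and Bu4NF gives 12, so that the benzylic oxygen is never free in acidic methanol.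

**Step 1.**
- What may go wrong: alkylation may run on to the bis-ether, and under carbonate the malonate anion of 3 may cyclise onto the neighbouring ring A ester in a Dieckmann-type acyl transfer.
- Fallback: it sets out from 1 and comes back at 3. The O–C1' bond is made by Rh2(OAc)4-catalysed O–H insertion of dimethyl diazomalonate into 1 in CH2Cl2, a carbenoid reaction under neutral conditions in which no malonate anion and no phenoxide are present. It makes no new compound.

**Step 7.**
- What may go wrong: the chelated phenoxide may be alkylated too slowly, so that elimination of the tertiary chloride to the enyne takes over, and the benzylic alcohol may then begin to compete.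
- Fallback: it sets out from 12 and comes back at 15, passing over 14. Pd(PPh3)4-catalysed decarboxylative O-allylation with tert-butyl 2-methylbut-3-en-2-yl carbonate in THF at 0 °C (Tsuji–Trost type) lets the phenoxide attack the more substituted terminus of the 1,1-dimethylallyl palladium complex under kinetic control and gives the tertiary allyl ether directly. It makes no new compound.

## Further compounds

F1 | step 4 | 5-{[tert-butyl(dimethyl)silyl]oxy}pent-3-yn-2-one | CC(=O)C#CCO[Si](C)(C)C(C)(C)C
F2 | step 4 | methyl 6-({[tert-butyl(dimethyl)silyl]oxy}methyl)-1-[3-hydroxy-2-(methoxycarbonyl)-5-methylphenoxy]-2,4-dioxocyclohex-5-ene-1-carboxylate (racemic) | COC(=O)C1(Oc2cc(C)cc(O)c2C(=O)OC)C(=O)CC(=O)C=C1CO[Si](C)(C)C(C)(C)C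
F3 | step 4 | methyl 2-[2-({[tert-butyl(dimethyl)silyl]oxy}methyl)-4,6-dihydroxyphenoxy]-6-hydroxy-4-methylbenzoate | COC(=O)c1c(O)cc(C)cc1Oc1c(O)cc(O)cc1CO[Si](C)(C)C(C)(C)C
F4 | step 4 | methyl 2-[2-({[tert-butyl(dimethyl)silyl]oxy}methyl)-4,6-dimethoxyphenoxy]-6-hydroxy-4-methylbenzoate | COC(=O)c1c(O)cc(C)cc1Oc1c(OC)cc(OC)cc1CO[Si](C)(C)C(C)(C)C
F5 | step 6 | methyl 2-{2,4-dihydroxy-6-[(triisopropylsilyloxy)methyl]phenoxy}-6-hydroxy-4-methylbenzoate | COC(=O)c1c(O)cc(C)cc1Oc1c(O)cc(O)cc1CO[Si](C(C)C)(C(C)C)C(C)C
F6 | step 6 | methyl 2-{2,4-dimethoxy-6-[(triisopropylsilyloxy)methyl]phenoxy}-6-hydroxy-4-methylbenzoate | COC(=O)c1c(O)cc(C)cc1Oc1c(OC)cc(OC)cc1CO[Si](C(C)C)(C(C)C)C(C)C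
F0 | step 1 | none | none
F0 | step 7 | none | none
A1 | alternative 1 | 2-{2-[(methoxymethoxy)methyl]-4,6-dimethoxyphenoxy}-6-(methoxymethoxy)-4-methyl-5-(3-methylbut-2-enyl)benzoic acid | COCOCc1cc(OC)cc(OC)c1Oc1cc(C)c(CC=C(C)C)c(OCOC)c1C(=O)O
A2 | alternative 1 | 3-(methoxymethoxy)-5-methyl-4-(3-methylbut-2-enyl)-2-(trimethylsilyl)phenyl trifluoromethanesulfonate | C[Si](C)(C)c1c(OS(=O)(=O)C(F)(F)F)cc(C)c(CC=C(C)C)c1OCOC
A3 | alternative 1 | 2,4-dimethoxy-6-[(methoxymethoxy)methyl]phenol | COCOCc1cc(OC)cc(OC)c1O
A4 | alternative 2 | 5-[2-({[tert-butyl(dimethyl)silyl]oxy}methyl)-4,6-dimethoxyphenoxy]-3-methyl-2-(3-methylbut-2-enyl)phenol | Cc1cc(Oc2c(CO[Si](C)(C)C(C)(C)C)cc(OC)cc2OC)cc(O)c1CC=C(C)C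
A5 | alternative 2 | (3E)-1-diazo-3,7-dimethylocta-3,6-dien-2-one | CC(C)=CC/C=C(\C)C(=O)C=[N+]=[N-]
A6 | alternative 2 | tert-butyl[(2-ethynyloxy-3,5-dimethoxyphenyl)methoxy]dimethylsilane | C#COc1c(CO[Si](C)(C)C(C)(C)C)cc(OC)cc1OC
A7 | alternative 3 | methyl 6-[2-({[tert-butyl(dimethyl)silyl]oxy}methyl)-4,6-dimethoxyphenoxy]-2-(methoxymethoxy)-4-methyl-3-(3-methylbut-2-enyl)benzoate | COCOc1c(CC=C(C)C)c(C)cc(Oc2c(CO[Si](C)(C)C(C)(C)C)cc(OC)cc2OC)c1C(=O)OC
A8 | alternative 3 | methyl 4-(methoxymethoxy)-6-methyl-5-(3-methylbut-2-enyl)-2-oxo-2H-pyran-3-carboxylate | COC(=O)C1=C(OCOC)C(CC=C(C)C)=C(C)OC1=O
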